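**Retrosynthetic overview**

- The strategy rests on the side-chain carbinol C2′. It lies between the benzylic methylene C1′, bonded to the 2,4,6-trioxygenated (phloroglucinol) ring, and C3′, which carries the exocyclic methylidene. C1′–C2′–C3′ is therefore the β-carbon, α-carbon and carbonyl carbon of an (E)-aryl enone.
- Late disconnections: the benzoyl C–C bond (ring lithiation and Weinreb amide), the C1′–H bond (hydride opening of a benzylic oxirane C–O bond) and C3′=CH2 (Wittig reaction on an epoxy ketone).
- Key disconnection: the C2′–O and C1′–O bonds of a trans-oxirane, made by catalytic asymmetric nucleophilic epoxidation of the enone.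
- The enone comes from tris-MOM phloroglucinaldehyde and the methyl-side enolate of 6-methylhept-5-en-2-one.
- Ring order: both benzene rings are bought. The only ring formed is the oxirane (step 4), and it is opened again in step 6.

Key step: step 4

Remark: the side chain is numbered C1′ (benzylic) to C7′. The ligand sense in step 4, (S)-BINOL giving the (αR,βS) epoxy ketone, is assumed from the behaviour of simple (E)-β-aryl enones; if correlation at alcohol 11 shows the opposite sense, the antipodal ligand is used.

**Route**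

Step 1
Reactants: 1 2,4,6-trihydroxybenzaldehyde; 2 chloromethyl methyl ether
Product: 3 2,4,6-tris(methoxymethoxy)benzaldehyde
Conditions: NaH, DMF, 0 °C; then MOMCl, 0 °C → rt
Reagents that add atoms: chloromethyl methyl ether, COCCl
Why: Williamson-type O-alkylation of all three phenoxides (NaH also deprotonates the two chelated ortho hydroxyls); the MOM ethers tolerate base, hydroperoxide, ylide and hydride and later direct the ring lithiation.

Step 2
Reactants: 3 2,4,6-tris(methoxymethoxy)benzaldehyde; 4 6-methylhept-5-en-2-one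
Product: 6 rac-1-hydroxy-7-methyl-1-[2,4,6-tris(methoxymethoxy)phenyl]oct-6-en-3-one, via lithium enolate 5 (not isolated)
Conditions: LDA (commercial solution), THF, −78 °C; then 3, −78 °C; AcOH quench at −78 °C
Reagents that add atoms: none
Why: Directed (crossed) aldol addition in which kinetic deprotonation places the enolate on the methyl side of the ketone and the non-enolisable aldehyde is the only acceptor; the new carbinol centre is racemic and is removed in step 3.

Step 3
Reactants: 6 rac-1-hydroxy-7-methyl-1-[2,4,6-tris(methoxymethoxy)phenyl]oct-6-en-3-one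
Product: 8 (1E)-7-methyl-1-[2,4,6-tris(methoxymethoxy)phenyl]octa-1,6-dien-3-one, via benzylic mesylate 7 (not isolated)
Conditions: MsCl, Et3N (excess), CH2Cl2, 0 °C → rt
Reagents that add atoms: none
Why: Mesylation followed by E1cB β-elimination of the β-sulfonyloxy ketone gives the conjugated enone, and the di-ortho-substituted aryl group enforces the (E) geometry.

Step 4
Reactants: 8 (1E)-7-methyl-1-[2,4,6-tris(methoxymethoxy)phenyl]octa-1,6-dien-3-one
Product: 9 5-methyl-1-{(2R,3S)-3-[2,4,6-tris(methoxymethoxy)phenyl]oxiran-2-yl}hex-4-en-1-one (trans)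
Conditions: La(O-i-Pr)3 (cat.), (S)-BINOL (cat.), Ph3As=O (cat.), TBHP (decane solution), 4 Å MS, THF, rt
Reagents that add atoms: tert-butyl hydroperoxide, CC(C)(C)OO
Why: The lanthanum–binaphthoxide–arsine oxide complex carries the hydroperoxide as a La–OO-t-Bu unit and activates the enone carbonyl, so the peroxide oxygen adds to C1′ (the β-carbon) in conjugate fashion and gives a lanthanum β-peroxy enolate. The enolate carbon C2′ then displaces tert-butoxide from the proximal peroxide oxygen in a 3-exo-tet closure, which forms the C2′–O bond and closes the oxirane with the trans relationship of the (E)-alkene carried over. The closest known reaction type is the catalytic asymmetric Weitz–Scheffer (nucleophilic) epoxidation of (E)-β-aryl alkyl enones with lanthanide–binaphthol catalysts and alkyl hydroperoxides. Both new centres, C1′ (S) and C2′ (R), are fixed by the enone face that the (S)-BINOL ligand sphere presents to the bound peroxide; only C2′ is needed later. The step needs chemoselectivity for the enone alkene over the C6′=C7′ trisubstituted alkene, and this is secured because the oxidant is a nucleophile that attacks only the electron-poor double bond. It also needs a sufficiently electrophilic β-carbon, which the twist of the di-ortho-substituted aryl ring out of conjugation with the enone should preserve.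

Step 5
Reactants: 9 5-methyl-1-{(2R,3S)-3-[2,4,6-tris(methoxymethoxy)phenyl]oxiran-2-yl}hex-4-en-1-one
Product: 10 (2S,3S)-2-(6-methylhepta-1,5-dien-2-yl)-3-[2,4,6-tris(methoxymethoxy)phenyl]oxirane
Conditions: Ph3PCH3Br, KHMDS (slightly less than the salt), THF, 0 °C; then 9, 0 °C → rt; filtration through basic alumina, used without storage
Reagents that add atoms: methyltriphenylphosphonium bromide, C[P+](c1ccccc1)(c1ccccc1)c1ccccc1.[Br-]
Why: Wittig methylenation of an α,β-epoxy ketone, in which the non-stabilised ylide adds to the carbonyl faster than it attacks the oxirane and C2′ cannot enolise because it is an oxirane carbon; the change of the C2′ descriptor from R to S is a CIP priority change only.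

Step 6
Reactants: 10 (2S,3S)-2-(6-methylhepta-1,5-dien-2-yl)-3-[2,4,6-tris(methoxymethoxy)phenyl]oxirane
Product: 11 (2R)-7-methyl-3-methylidene-1-[2,4,6-tris(methoxymethoxy)phenyl]oct-6-en-2-ol
Conditions: DIBAL-H (excess), CH2Cl2, −78 °C → −40 °C; aq. Rochelle salt
Reagents that add atoms: none
Why: Lewis-acid-assisted reductive epoxide opening, in which aluminium coordination weakens the C1′–O bond (benzylic to the 2,4,6-trioxygenated ring, so by far the better carrier of positive charge than allylic C2′) and hydride is delivered to C1′; the C2′–O bond is untouched, so C2′ keeps its configuration and reads R in the product.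

Step 7
Reactants: 11 (2R)-7-methyl-3-methylidene-1-[2,4,6-tris(methoxymethoxy)phenyl]oct-6-en-2-ol
Product: 12 tert-butyldimethyl({(2R)-7-methyl-3-methylidene-1-[2,4,6-tris(methoxymethoxy)phenyl]oct-6-en-2-yl}oxy)silane
Conditions: TBSCl, imidazole, DMF, rt
Reagents that add atoms: tert-butyldimethylsilyl chloride, CC(C)(C)[Si](C)(C)Cl
Why: Imidazole-mediated silylation of the secondary alcohol, which removes the acidic O–H before the organolithium step and does not touch the stereocentre.

Step 8
Reactants: 12 tert-butyldimethyl({(2R)-7-methyl-3-methylidene-1-[2,4,6-tris(methoxymethoxy)phenyl]oct-6-en-2-yl}oxy)silane; 13 N-methoxy-N-methylbenzamide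
Product: 16 {3-[(2R)-2-(tert-butyldimethylsilyloxy)-7-methyl-3-methylideneoct-6-en-1-yl]-2,4,6-tris(methoxymethoxy)phenyl}(phenyl)methanone, via aryllithium 14 (not isolated), via lithium hemiaminal 15 (not isolated)
Conditions: n-BuLi, THF, −78 → 0 °C; then 13, −78 °C → rt; aq. NH4Cl
Reagents that add atoms: N-methoxy-N-methylbenzamide, CON(C)C(=O)c1ccccc1
Why: Directed ortho-metalation at a ring C–H flanked by two MOM ethers (the two such positions are constitutionally equivalent), followed by Weinreb amide acylation, which stops at the ketone because the chelated tetrahedral adduct survives until the quench.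

Step 9
Reactants: 16 {3-[(2R)-2-(tert-butyldimethylsilyloxy)-7-methyl-3-methylideneoct-6-en-1-yl]-2,4,6-tris(methoxymethoxy)phenyl}(phenyl)methanone
Product: 17 {2,4,6-trihydroxy-3-[(2R)-2-hydroxy-7-methyl-3-methylideneoct-6-en-1-yl]phenyl}(phenyl)methanone (CNP0149425.1)
Conditions: HCl (dilute, aq.), MeOH, rt → 40 °C
Reagents that add atoms: none
Why: Acid-catalysed acetal exchange removes the three MOM groups (the two next to the benzoyl carbonyl fastest) and the same medium solvolyses the secondary silyl ether; C2′ is not expected to ionise under dilute acid because its allyl cation would have only a secondary and a primary terminus.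

**Compound list**

1 | 2,4,6-trihydroxybenzaldehyde | O=Cc1c(O)cc(O)cc1O | starting material
2 | chloromethyl methyl ether | COCCl | starting material
3 | 2,4,6-tris(methoxymethoxy)benzaldehyde | O=Cc1c(OCOC)cc(OCOC)cc1OCOC | intermediate
4 | 6-methylhept-5-en-2-one | CC(=O)CCC=C(C)C | starting material
5 | lithium 6-methylhepta-1,5-dien-2-olate (kinetic enolate, not isolated) | C=C(O[Li])CCC=C(C)C | intermediate
6 | rac-1-hydroxy-7-methyl-1-[2,4,6-tris(methoxymethoxy)phenyl]oct-6-en-3-one | CC(C)=CCCC(=O)CC(O)c1c(OCOC)cc(OCOC)cc1OCOC | intermediate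
7 | rac-7-methyl-3-oxo-1-[2,4,6-tris(methoxymethoxy)phenyl]oct-6-en-1-yl methanesulfonate (not isolated) | CC(C)=CCCC(=O)CC(OS(C)(=O)=O)c1c(OCOC)cc(OCOC)cc1OCOC | intermediate
8 | (1E)-7-methyl-1-[2,4,6-tris(methoxymethoxy)phenyl]octa-1,6-dien-3-one | CC(C)=CCCC(=O)/C=C/c1c(OCOC)cc(OCOC)cc1OCOC | intermediate
9 | 5-methyl-1-{(2R,3S)-3-[2,4,6-tris(methoxymethoxy)phenyl]oxiran-2-yl}hex-4-en-1-one | CC(C)=CCCC(=O)[C@@H]1O[C@H]1c1c(OCOC)cc(OCOC)cc1OCOC | intermediate
10 | (2S,3S)-2-(6-methylhepta-1,5-dien-2-yl)-3-[2,4,6-tris(methoxymethoxy)phenyl]oxirane | C=C(CCC=C(C)C)[C@@H]1O[C@H]1c1c(OCOC)cc(OCOC)cc1OCOC | intermediate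
11 | (2R)-7-methyl-3-methylidene-1-[2,4,6-tris(methoxymethoxy)phenyl]oct-6-en-2-ol | C=C(CCC=C(C)C)[C@H](O)Cc1c(OCOC)cc(OCOC)cc1OCOC | intermediate
12 | tert-butyldimethyl({(2R)-7-methyl-3-methylidene-1-[2,4,6-tris(methoxymethoxy)phenyl]oct-6-en-2-yl}oxy)silane | C=C(CCC=C(C)C)[C@H](O[Si](C)(C)C(C)(C)C)Cc1c(OCOC)cc(OCOC)cc1OCOC | intermediate
13 | N-methoxy-N-methylbenzamide | CON(C)C(=O)c1ccccc1 | starting material
14 | {3-[(2R)-2-(tert-butyldimethylsilyloxy)-7-methyl-3-methylideneoct-6-en-1-yl]-2,4,6-tris(methoxymethoxy)phenyl}lithium (not isolated) | C=C(CCC=C(C)C)[C@H](O[Si](C)(C)C(C)(C)C)Cc1c(OCOC)cc(OCOC)c([Li])c1OCOC | intermediate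
15 | lithium alkoxide of the tetrahedral adduct of 14 with 13 (carbinol centre undefined, not isolated) | C=C(CCC=C(C)C)[C@H](O[Si](C)(C)C(C)(C)C)Cc1c(OCOC)cc(OCOC)c(C(O[Li])(N(C)OC)c2ccccc2)c1OCOC | intermediate
16 | {3-[(2R)-2-(tert-butyldimethylsilyloxy)-7-methyl-3-methylideneoct-6-en-1-yl]-2,4,6-tris(methoxymethoxy)phenyl}(phenyl)methanone | C=C(CCC=C(C)C)[C@H](O[Si](C)(C)C(C)(C)C)Cc1c(OCOC)cc(OCOC)c(C(=O)c2ccccc2)c1OCOC | intermediate
17 | {2,4,6-trihydroxy-3-[(2R)-2-hydroxy-7-methyl-3-methylideneoct-6-en-1-yl]phenyl}(phenyl)methanone | C=C(CCC=C(C)C)[C@H](O)Cc1c(O)cc(O)c(C(=O)c2ccccc2)c1O | target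

**Step count and risks**

Total step count: 9. Longest linear sequence: 9 steps (from 1 to 17).

Steps most likely to fail:

1. Step 4 (asymmetric epoxidation). The di-ortho-substituted, electron-rich aryl group may slow the conjugate addition of the peroxide, and the six MOM oxygens may bind lanthanum and erode the enantioface selection. The fallback moves the stereocontrol to a ketone reduction; it sets out from enone 8 and comes back at alcohol 11. Alkaline hydrogen peroxide (30% H2O2, NaOH, MeOH, 0 °C) should give the racemic trans epoxy ketone rac-5-methyl-1-{3-[2,4,6-tris(methoxymethoxy)phenyl]oxiran-2-yl}hex-4-en-1-one F1. Methylenation as in step 5 should give the racemic vinyl epoxide rac-trans-2-(6-methylhepta-1,5-dien-2-yl)-3-[2,4,6-tris(methoxymethoxy)phenyl]oxirane F2. DIBAL-H opening as in step 6 should give the racemic alcohol rac-7-methyl-3-methylidene-1-[2,4,6-tris(methoxymethoxy)phenyl]oct-6-en-2-ol F3. Dess–Martin periodinane (NaHCO3, CH2Cl2) would oxidise this to the achiral α-methylidene ketone 7-methyl-3-methylidene-1-[2,4,6-tris(methoxymethoxy)phenyl]oct-6-en-2-one F4. Corey–Bakshi–Shibata reduction with the (S)-methyl oxazaborolidine and catecholborane (toluene, −78 °C), in which the branched alkenyl group acts as the large substituent, should then return (R)-alcohol 11.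

2. Step 6 (hydride opening). The strongly stabilised benzylic cation may undergo a 1,2-hydride shift before hydride arrives, and the resulting ketone would be reduced to racemised alcohol. Hydride may also be delivered in SN2′ fashion to the methylidene with loss of the C2′–O bond. The fallback sets out from vinyl epoxide 10 and comes back at alcohol 11. Thiophenol with a catalytic mild Lewis acid (InCl3 or LiClO4, CH2Cl2, 0 °C) should trap C1′ with a soft nucleophile that is present in excess, giving the β-hydroxy sulfide (2S)-7-methyl-3-methylidene-1-(phenylsulfanyl)-1-[2,4,6-tris(methoxymethoxy)phenyl]oct-6-en-2-ol F5 as a mixture of C1′ epimers. Radical desulfurisation (Bu3SnH, AIBN, toluene, 80 °C) should then cleave the benzylic C–S bond without touching C2′ and give 11.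

3. Step 9 (global deprotection). Brønsted acid may protonate the C3′ methylidene and let an ortho phenol close a chroman ring, or may add methanol to the C6′=C7′ alkene, before the MOM ether para to the benzoyl group has been cleaved. The fallback sets out from 16 and comes back at 17 by a two-stage, aprotic deprotection. TMSOTf with 2,2′-bipyridyl (CH2Cl2, 0 °C) should convert the aryl MOM ethers into the tris(trimethylsilyl) ether {3-[(2R)-2-(tert-butyldimethylsilyloxy)-7-methyl-3-methylideneoct-6-en-1-yl]-2,4,6-tris(trimethylsilyloxy)phenyl}(phenyl)methanone F6, which is not isolated. Aqueous work-up should hydrolyse it to the triphenol {3-[(2R)-2-(tert-butyldimethylsilyloxy)-7-methyl-3-methylideneoct-6-en-1-yl]-2,4,6-trihydroxyphenyl}(phenyl)methanone F7. Buffered fluoride (HF·pyridine in pyridine/THF, 0 °C) should then remove the silyl ether and give 17.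

Further compounds
F1 | step 4 | rac-5-methyl-1-{3-[2,4,6-tris(methoxymethoxy)phenyl]oxiran-2-yl}hex-4-en-1-one (racemic trans; one enantiomer drawn) | CC(C)=CCCC(=O)[C@@H]1O[C@H]1c1c(OCOC)cc(OCOC)cc1OCOC
F2 | step 4 | rac-trans-2-(6-methylhepta-1,5-dien-2-yl)-3-[2,4,6-tris(methoxymethoxy)phenyl]oxirane (racemic trans; one enantiomer drawn) | C=C(CCC=C(C)C)[C@@H]1O[C@H]1c1c(OCOC)cc(OCOC)cc1OCOC
F3 | step 4 | rac-7-methyl-3-methylidene-1-[2,4,6-tris(methoxymethoxy)phenyl]oct-6-en-2-ol (racemate) | C=C(CCC=C(C)C)C(O)Cc1c(OCOC)cc(OCOC)cc1OCOC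
F4 | step 4 | 7-methyl-3-methylidene-1-[2,4,6-tris(methoxymethoxy)phenyl]oct-6-en-2-one | C=C(CCC=C(C)C)C(=O)Cc1c(OCOC)cc(OCOC)cc1OCOC
F5 | step 6 | (2S)-7-methyl-3-methylidene-1-(phenylsulfanyl)-1-[2,4,6-tris(methoxymethoxy)phenyl]oct-6-en-2-ol (C1 epimers) | C=C(CCC=C(C)C)[C@H](O)C(Sc1ccccc1)c1c(OCOC)cc(OCOC)cc1OCOC
F6 | step 9 | {3-[(2R)-2-(tert-butyldimethylsilyloxy)-7-methyl-3-methylideneoct-6-en-1-yl]-2,4,6-tris(trimethylsilyloxy)phenyl}(phenyl)methanone | C=C(CCC=C(C)C)[C@H](O[Si](C)(C)C(C)(C)C)Cc1c(O[Si](C)(C)C)cc(O[Si](C)(C)C)c(C(=O)c2ccccc2)c1O[Si](C)(C)C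
F7 | step 9 | {3-[(2R)-2-(tert-butyldimethylsilyloxy)-7-methyl-3-methylideneoct-6-en-1-yl]-2,4,6-trihydroxyphenyl}(phenyl)methanone | C=C(CCC=C(C)C)[C@H](O[Si](C)(C)C(C)(C)C)Cc1c(O)cc(O)c(C(=O)c2ccccc2)c1O
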